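**Retrosynthetic overview**
- 17 ⇒ 4-ketone 15. Hydride goes onto C4, then C4 is corrected to 4β by reversible ionisation (A-ring quinone-methide cation) and axial return of water.
- 15 ⇒ chalcone 13. Ring C closes from the 2'-oxygen to Cβ as in the chalcone → flavanone → dihydroflavonol pathway. Oxygenation and ring closure run in one flask through the (αR,βS)-epoxide 14, which sets C3 and then C2.
- 13 ⇒ aryllithium 12 + p-coumaric Weinreb amide 11. Arene 6 is mirror-symmetric, so the acylation site is unambiguous. 6 ⇒ 5-methoxyresorcinol 1 by bis-MOM protection and directed lithiation/prenylation.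
- Ring order: rings A and B are bought; ring C is the only ring formed (step 6).

Assumption: the SMILES reads as (2R,3S,4S), that is 2α-aryl, 3β-OH, 4β-OH (2,3-trans-3,4-cis); poly-L-leucine is bought as a catalyst.

**Step 1**
Reactants: 1 5-methoxyresorcinol; 2 chloromethyl methyl ether (MOMCl)
Product: 3 1-methoxy-3,5-bis(methoxymethoxy)benzene
Conditions: MOMCl (2.5 equiv), i-Pr2NEt (3 equiv), CH2Cl2, 0 °C to rt
Reagents that add atoms: chloromethyl methyl ether, COCCl
Why: Williamson-type O-alkylation of both phenols gives the bis-acetal, which directs both later lithiations and falls off in the acid stage of step 6; no stereocentre is formed.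

**Step 2**
Reactants: 3 1-methoxy-3,5-bis(methoxymethoxy)benzene; 4 prenyl bromide
Product: 6 5-methoxy-1,3-bis(methoxymethoxy)-2-prenylbenzene, via aryllithium 5 (not isolated)
Conditions: n-BuLi (1.1 equiv), THF, 0 °C, 1 h; then CuI (10 mol %), prenyl bromide (1.2 equiv), −78 °C to rt
Reagents that add atoms: prenyl bromide, CC(C)=CCBr; n-butyllithium, [Li]CCCC (lithium of 5 only)
Why: Directed ortho-metalation removes the proton between the two chelating OMOM groups (stronger directors than OMe), and copper-catalysed SN2 allylation at the primary carbon of prenyl bromide leaves a mirror-symmetric arene whose two remaining ring positions are equivalent.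

**Step 3**
Reactants: 7 (E)-p-coumaric acid; 8 N,O-dimethylhydroxylamine hydrochloride
Product: 10 (E)-3-(4-hydroxyphenyl)-N-methoxy-N-methylacrylamide, via acyl imidazole 9 (not isolated)
Conditions: CDI (1.1 equiv), THF, rt, 1 h; then MeNH(OMe)·HCl (1.3 equiv), rt, 12 h
Reagents that add atoms: N,O-dimethylhydroxylamine hydrochloride, CNOC.Cl; 1,1'-carbonyldiimidazole, O=C(n1ccnc1)n1ccnc1 (imidazolyl group of 9 only)
Why: Weinreb amide synthesis by CDI activation and aminolysis, in which the carboxylic acid reacts faster than the phenol and the E-alkene is untouched.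

**Step 4**
Reactants: 10 (E)-3-(4-hydroxyphenyl)-N-methoxy-N-methylacrylamide; 2 chloromethyl methyl ether
Product: 11 (E)-N-methoxy-3-[4-(methoxymethoxy)phenyl]-N-methylacrylamide
Conditions: MOMCl (1.3 equiv), i-Pr2NEt (1.6 equiv), CH2Cl2, 0 °C to rt
Reagents that add atoms: chloromethyl methyl ether, COCCl
Why: Phenol O-alkylation (MOM protection) removes the acidic proton before the organolithium step and prevents a B-ring phenoxide from deactivating the enone in the nucleophilic epoxidation.

**Step 5**
Reactants: 6 5-methoxy-1,3-bis(methoxymethoxy)-2-prenylbenzene; 11 (E)-N-methoxy-3-[4-(methoxymethoxy)phenyl]-N-methylacrylamide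
Product: 13 (E)-6'-methoxy-2',4',4-tris(methoxymethoxy)-3'-prenylchalcone, via aryllithium 12 (not isolated)
Conditions: n-BuLi (1.1 equiv), THF, 0 °C, 45 min; then 11 (1.0 equiv), −78 °C to 0 °C; aqueous work-up
Reagents that add atoms: Weinreb amide 11, CON(C)C(=O)/C=C/c1ccc(OCOC)cc1; n-butyllithium, [Li]CCCC (lithium of 12 only)
Why: The second directed ortho-metalation can only occur at one of the two equivalent positions between OMOM and OMe, so the xanthohumol substitution pattern arises without a regiochemical choice, and the Weinreb ketone synthesis (1,2-addition) stops at the E-enone.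

**Step 6**
Reactants: 13 (E)-6'-methoxy-2',4',4-tris(methoxymethoxy)-3'-prenylchalcone
Product: 15 (2R,3R)-3,7,4'-trihydroxy-5-methoxy-8-prenylflavanone, via (αR,βS)-epoxide 14 (not isolated)
Conditions: poly-L-leucine (20 wt %), urea·H2O2 (1.3 equiv), DBU (1.3 equiv), THF, rt; polymer filtered off, Me2S (0.3 equiv, destroys excess peroxide); then HCl/MeOH (ca. 1 M free acid), 45 °C, 1 h; 15 recrystallised from aqueous MeOH to raise ee
Reagents that add atoms: urea–hydrogen peroxide, OO.NC(N)=O (one oxygen: epoxide oxygen of 14, then 3-OH of 15)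
Why: Juliá–Colonna epoxidation with helical poly-L-leucine gives the (αR,βS)-trans-epoxide at the electron-poor enone only (the prenyl alkene is inert to HOO−) and so fixes C3; methanolic HCl then removes the three MOM groups and opens the oxirane at the p-oxybenzylic Cβ, where the freed 2'-phenol closes ring C by 6-endo attack in the chalcone-isomerase sense, with inversion at Cβ and the thermodynamic preference both leading to the 2,3-trans (2R,3R) product.

**Step 7**
Reactants: 15 (2R,3R)-3,7,4'-trihydroxy-5-methoxy-8-prenylflavanone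
Product: 17 (2R,3S,4S)-5-O-methyl-8-prenylafzelechin-4β-ol, via 4α-ol 16 (not isolated)
Conditions: NaBH4 (4 equiv), THF/H2O 4:1, 0 °C, 1 h; then diluted with degassed H2O to ca. 5 mM, AcOH to pH 3.5–4, Ar, 35 °C, 3–6 h; neutralised, EtOAc extraction, Sephadex LH-20 or RP-18 separation, recovered 16 recycled
Reagents that add atoms: water, O (oxygen of the 4β-hydroxyl after the solvolytic exchange)
Why: Borohydride reduction along the axial β trajectory gives the 3,4-trans 4α-ol 16, whose phloroglucinol-type benzylic C4–OH ionises reversibly in dilute acid (SN1, the known trans-to-cis epimerisation of leucoanthocyanidins), so water returns axially on the β face to give the 3,4-cis 4β-ol, whose pseudo-axial hydroxyl also avoids the peri clash with the 5-methoxy group, while C2 and C3 are untouched.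

**Compound list**
1 | 5-methoxyresorcinol (3,5-dihydroxyanisole) | COc1cc(O)cc(O)c1 | starting material
2 | chloromethyl methyl ether (MOMCl) | COCCl | starting material
3 | 1-methoxy-3,5-bis(methoxymethoxy)benzene | COCOc1cc(OC)cc(OCOC)c1 | intermediate
4 | prenyl bromide (1-bromo-3-methylbut-2-ene) | CC(C)=CCBr | starting material
5 | [4-methoxy-2,6-bis(methoxymethoxy)phenyl]lithium | [Li]c1c(OCOC)cc(OC)cc1OCOC | intermediate
6 | 5-methoxy-1,3-bis(methoxymethoxy)-2-(3-methylbut-2-enyl)benzene | COCOc1cc(OC)cc(OCOC)c1CC=C(C)C | intermediate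
7 | (E)-p-coumaric acid | OC(=O)/C=C/c1ccc(O)cc1 | starting material
8 | N,O-dimethylhydroxylamine hydrochloride | CNOC.Cl | starting material
9 | (E)-3-(4-hydroxyphenyl)-1-(imidazol-1-yl)prop-2-en-1-one | O=C(/C=C/c1ccc(O)cc1)n1ccnc1 | intermediate
10 | (E)-3-(4-hydroxyphenyl)-N-methoxy-N-methylacrylamide | CON(C)C(=O)/C=C/c1ccc(O)cc1 | intermediate
11 | (E)-N-methoxy-3-[4-(methoxymethoxy)phenyl]-N-methylacrylamide | CON(C)C(=O)/C=C/c1ccc(OCOC)cc1 | intermediate
12 | [6-methoxy-2,4-bis(methoxymethoxy)-3-(3-methylbut-2-enyl)phenyl]lithium | [Li]c1c(OC)cc(OCOC)c(CC=C(C)C)c1OCOC | intermediate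
13 | (E)-1-[6-methoxy-2,4-bis(methoxymethoxy)-3-(3-methylbut-2-enyl)phenyl]-3-[4-(methoxymethoxy)phenyl]prop-2-en-1-one (tri-O-MOM-xanthohumol) | COCOc1ccc(/C=C/C(=O)c2c(OC)cc(OCOC)c(CC=C(C)C)c2OCOC)cc1 | intermediate
14 | (αR,βS)-trans-epoxide of 13: [6-methoxy-2,4-bis(methoxymethoxy)-3-prenylphenyl] (2R,3S)-3-[4-(methoxymethoxy)phenyl]oxiran-2-yl ketone | COCOc1cc(OC)c(C(=O)[C@@H]2O[C@H]2c2ccc(OCOC)cc2)c(OCOC)c1CC=C(C)C | intermediate
15 | (2R,3R)-3,7-dihydroxy-2-(4-hydroxyphenyl)-5-methoxy-8-(3-methylbut-2-enyl)chroman-4-one (2,3-trans) | COc1cc(O)c(CC=C(C)C)c2c1C(=O)[C@H](O)[C@@H](c1ccc(O)cc1)O2 | intermediate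
16 | (2R,3S,4R)-5-O-methyl-8-prenylafzelechin-4α-ol (2,3-trans-3,4-trans) | COc1cc(O)c(CC=C(C)C)c2c1[C@@H](O)[C@H](O)[C@@H](c1ccc(O)cc1)O2 | intermediate
17 | (2R,3S,4S)-5-O-methyl-8-prenylafzelechin-4β-ol (2,3-trans-3,4-cis) | COc1cc(O)c(CC=C(C)C)c2c1[C@H](O)[C@H](O)[C@@H](c1ccc(O)cc1)O2 | target

**Totals**
Total step count: 7.
Longest linear sequence: 5 (steps 1, 2, 5, 6, 7).

**Three steps most likely to fail**

**Step 6.**
- Risk: The enantioselectivity of polyleucine epoxidation is known to drop for 2',6'-dioxygenated chalcones, whose aroyl group is twisted out of conjugation. The acid stage can also lose material to aroyl migration or to chroman formation at the prenyl group.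
- Fallback: Take the absolute configuration from a kinetic resolution at the hydride stage instead of from the epoxidation. It sets out from 13. H2O2/NaOH in MeOH–THF gives the racemic trans-epoxide, that is 14 together with its mirror image (αS,βR)-epoxide F1. HCl/MeOH as before gives the racemic trans-dihydroflavonol, that is 15 together with (2S,3S)-dihydroflavonol F2. Noyori–Ikariya transfer hydrogenation follows, with RuCl[(S,S)-TsDPEN](p-cymene), HCO2H/Et3N, EtOAc, stopped near half conversion. It reduces only 15, because for this enantiomer the face chosen by the catalyst is also the axial β face. F2 stays a ketone and is removed by chromatography. The fallback comes back to the route at 16, which is epimerised as in the second half of step 7.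

**Step 7.**
- Risk: The equilibrium between 16 and 17 may not lie far enough towards 17. The C4 cation can also be intercepted by C6 of a second molecule, giving proanthocyanidin-type oligomers.
- Fallback: Template the cis-diol instead of relying on the free equilibrium. It sets out from 16, isolated after a neutral work-up of the borohydride reduction, and uses PhB(OH)2 (1.1 equiv) and PPTS (5 mol %) in MeCN at rt. Boron first binds the 3-OH and hands one of its own hydroxyls to the C4 cation on the same β face. Only the 3,4-cis diol can close the five-membered ring, so the epimer mixture drains into cyclic 3,4-cis phenylboronate F3. Pinacol in EtOAc at neutral pH then takes over the boron and releases 17, where the fallback comes back to the route.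

**Step 5.**
- Risk: n-BuLi may deprotonate the benzylic/allylic CH2 of 6. The hindered, basic aryllithium 12 may also add to the β-carbon of 11 or degrade the N-methoxy amide by elimination.
- Fallback: An organolithium-free, classical assembly of the same chalcone, setting out from 1. Ac2O/BF3·OEt2 (Friedel–Crafts acylation, only moderately regioselective) gives 2,4-dihydroxy-6-methoxyacetophenone F4. Prenyl bromide 4 with KOH in aqueous MeOH at 0 °C C-alkylates the carbon between the two hydroxyls to give 2,4-dihydroxy-6-methoxy-3-prenylacetophenone F5. NaH and 2 in DMF give 6-methoxy-2,4-bis(methoxymethoxy)-3-prenylacetophenone F6. Claisen–Schmidt condensation (KOH, EtOH, rt) with 4-(methoxymethoxy)benzaldehyde F7, made from 4-hydroxybenzaldehyde and 2, gives 13, where the fallback comes back to the route.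

**Further compounds**
F1 | step 6 | (αS,βR)-epoxide (enantiomer of 14) | COCOc1cc(OC)c(C(=O)[C@H]2O[C@@H]2c2ccc(OCOC)cc2)c(OCOC)c1CC=C(C)C
F2 | step 6 | (2S,3S)-dihydroflavonol (enantiomer of 15) | COc1cc(O)c(CC=C(C)C)c2c1C(=O)[C@@H](O)[C@H](c1ccc(O)cc1)O2
F3 | step 7 | cyclic 3,4-cis phenylboronate of 17 | COc1cc(O)c(CC=C(C)C)c2c1[C@@H]1OB(c3ccccc3)O[C@@H]1[C@@H](c1ccc(O)cc1)O2
F4 | step 5 | 2,4-dihydroxy-6-methoxyacetophenone | CC(=O)c1c(O)cc(O)cc1OC
F5 | step 5 | 2,4-dihydroxy-6-methoxy-3-prenylacetophenone | CC(=O)c1c(OC)cc(O)c(CC=C(C)C)c1O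
F6 | step 5 | 6-methoxy-2,4-bis(methoxymethoxy)-3-prenylacetophenone | CC(=O)c1c(OC)cc(OCOC)c(CC=C(C)C)c1OCOC
F7 | step 5 | 4-(methoxymethoxy)benzaldehyde | COCOc1ccc(C=O)cc1
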